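**Strategy**

The route rests on disconnecting the C7–C1 bond between the benzylic carbinol carbon and C1 of the 3,4,5-trimethoxyphenyl ring. A non-chelating 3,4,5-trimethoxyphenyltitanium reagent is added to (R)-2-(4-allyl-2,6-dimethoxyphenoxy)propanal, so that one operation joins both halves and creates the C7 carbinol stereocentre. The step exploits the acyclic erythro C7–OH/C8–OAr pair: the C8–O(aryl) bond, installed from ethyl (S)-lactate by Mitsunobu inversion, serves as the polar Felkin–Anh control element, and the symmetrical trimethoxyphenyl ring makes its bromide an unambiguous nucleophile precursor. The aldehyde is reached in two steps without protecting groups.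

Key step: step 3

Remark: neolignan numbering is used (C7 = benzylic carbinol carbon, C8 = aryloxy-bearing carbon, C9 = methyl). The target is the erythro (7S,8R) isomer, i.e. (1S,2R)-2-(4-allyl-2,6-dimethoxyphenoxy)-1-(3,4,5-trimethoxyphenyl)propan-1-ol.

**Route**

Step 1
Reactants: 1 4-allyl-2,6-dimethoxyphenol; 2 ethyl (S)-lactate
Product: 3 ethyl (R)-2-(4-allyl-2,6-dimethoxyphenoxy)propanoate
Conditions: PPh3, DIAD, THF, 0 °C → rt
Reagents that add atoms: none
Why: Mitsunobu etherification, in which the phenoxide of 1 (pKa about 10) displaces the alkoxyphosphonium of the α-hydroxy ester by SN2, so the lactate centre should be inverted from S to R and thereby set C8 of the target.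

Step 2
Reactants: 3 ethyl (R)-2-(4-allyl-2,6-dimethoxyphenoxy)propanoate
Product: 5 (R)-2-(4-allyl-2,6-dimethoxyphenoxy)propanal, via aluminium hemiacetal 4 (not isolated)
Conditions: DIBAL-H, CH2Cl2, −78 °C; then MeOH, aq. Rochelle salt; crude aldehyde used at once
Reagents that add atoms: none
Why: Partial ester reduction with DIBAL-H, in which the tetrahedral aluminium hemiacetal 4, held by chelation to the α-aryloxy oxygen, should persist at −78 °C and release the aldehyde only on work-up, while C8 and the terminal alkene are not touched.

Step 3
Reactants: 5 (R)-2-(4-allyl-2,6-dimethoxyphenoxy)propanal; 6 5-bromo-1,2,3-trimethoxybenzene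
Product: 10 target, via aryllithium 7 (not isolated), via aryltitanium 8 (not isolated), via titanium alkoxide 9 (not isolated)
Conditions: 6, n-BuLi, THF, −78 °C; ClTi(OiPr)3, −78 → −40 °C; then 5, −78 → 0 °C; aq. NH4Cl
Reagents that add atoms: none
Why: Bromine–lithium exchange converts 6 into aryllithium 7, which ClTi(OiPr)3 transmetalates to the weakly Lewis-acidic and weakly basic aryltitanium 8; this transfers its aryl group to the aldehyde carbon of 5 to give titanium alkoxide 9, hydrolysed to 10 on work-up. The closest known reaction type is the non-chelation-controlled (polar Felkin–Anh) 1,2-addition of organotitanium triisopropoxides to α-alkoxy aldehydes; no ring is closed. The new C7 stereocentre is controlled by C8: in the reactive conformer the C8–OAr bond, the best σ* acceptor, stands perpendicular to the carbonyl plane and anti to the incoming aryl group, which passes the C8–H and not the C8–CH3 and so attacks the Si face, which should give the (7S,8R) erythro alcohol. The step needs Felkin–Anh control to win over chelation control, and the coordinatively saturated Ti(OiPr)3 centre together with the poorly Lewis-basic, doubly ortho-flanked aryl ether oxygen should disfavour the five-membered chelate that would lead to the threo epimer. The low basicity of 8 should also prevent enolisation of the epimerisable α-aryloxy aldehyde and deprotonation of the benzylic allyl CH2, and the terminal alkene is inert. Any minor threo epimer should be removable by chromatography.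

**Compound list**

1 | 4-allyl-2,6-dimethoxyphenol (methoxyeugenol) | C=CCc1cc(OC)c(O)c(OC)c1 | starting material
2 | ethyl (S)-lactate | CCOC(=O)[C@H](C)O | starting material
3 | ethyl (R)-2-(4-allyl-2,6-dimethoxyphenoxy)propanoate | C=CCc1cc(OC)c(O[C@H](C)C(=O)OCC)c(OC)c1 | intermediate
4 | diisobutylaluminium ethyl hemiacetal of 5, hemiacetal carbon unassigned (formed in the flask, not isolated) | C=CCc1cc(OC)c(O[C@H](C)C(OCC)O[Al](CC(C)C)CC(C)C)c(OC)c1 | intermediate
5 | (R)-2-(4-allyl-2,6-dimethoxyphenoxy)propanal | C=CCc1cc(OC)c(O[C@H](C)C=O)c(OC)c1 | intermediate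
6 | 5-bromo-1,2,3-trimethoxybenzene | COc1cc(Br)cc(OC)c1OC | starting material
7 | (3,4,5-trimethoxyphenyl)lithium (formed in the flask, not isolated) | [Li]c1cc(OC)c(OC)c(OC)c1 | intermediate
8 | triisopropoxy(3,4,5-trimethoxyphenyl)titanium (formed in the flask, not isolated) | CC(C)O[Ti](OC(C)C)(OC(C)C)c1cc(OC)c(OC)c(OC)c1 | intermediate
9 | triisopropoxytitanium alkoxide of 10 (formed in the flask, not isolated) | C=CCc1cc(OC)c(O[C@H](C)[C@@H](O[Ti](OC(C)C)(OC(C)C)OC(C)C)c2cc(OC)c(OC)c(OC)c2)c(OC)c1 | intermediate
10 | (1S,2R)-2-(4-allyl-2,6-dimethoxyphenoxy)-1-(3,4,5-trimethoxyphenyl)propan-1-ol | C=CCc1cc(OC)c(O[C@H](C)[C@@H](O)c2cc(OC)c(OC)c(OC)c2)c(OC)c1 | target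

**Summary**

Total step count: 3.
Longest linear sequence: 3 steps (2 → 3 → 5 → 10).

**Steps most likely to fail**

Step 3. The facial selectivity may be insufficient if a chelated transition state competes with the Felkin–Anh one. A sluggish addition of the electron-rich aryltitanium could also leave time for epimerisation of the aldehyde at C8. The fallback forms the same C7–C1 bond by acyl substitution and sets C7 afterwards by reduction. It sets out from ester 3, which Me(MeO)NH·HCl and i-PrMgCl in THF at −20 °C should convert into the Weinreb amide (R)-2-(4-allyl-2,6-dimethoxyphenoxy)-N-methoxy-N-methylpropanamide F1. Aryllithium 7, made from 6 and n-BuLi as in step 3, should add to F1 at −78 °C to give the ketone (R)-2-(4-allyl-2,6-dimethoxyphenoxy)-1-(3,4,5-trimethoxyphenyl)propan-1-one F2. Chelation-controlled reduction of F2 with Zn(BH4)2 in Et2O at −20 °C should deliver hydride to the face of the zinc chelate that carries the C8–H, which gives the erythro alcohol; the fallback comes back to the route at 10.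

Step 1. The SN2 displacement on the alkoxyphosphonium may be slow because the phenoxide is flanked by two ortho-methoxy groups, so elimination or alkylation of the reduced azodicarboxylate could take over. The fallback replaces the redox condensation by a sulfonate displacement. It sets out from 2, which MsCl and Et3N in CH2Cl2 at 0 °C should convert into ethyl (S)-2-[(methylsulfonyl)oxy]propanoate F3. Phenol 1 with K2CO3 in MeCN at 60 °C should displace the mesylate of F3 with inversion; the fallback comes back to the route at 3.

Step 2. Over-reduction to the primary alcohol may occur if the aluminium hemiacetal collapses before the quench, and the aldehyde may epimerise at C8 during work-up. The fallback separates reduction and oxidation. It sets out from 3, which LiAlH4 in THF at 0 °C should reduce fully to (R)-2-(4-allyl-2,6-dimethoxyphenoxy)propan-1-ol F4. Oxidation of F4 with Dess–Martin periodinane and NaHCO3 in CH2Cl2 at 0 °C, just before use, should give the aldehyde; the fallback comes back to the route at 5.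

**Further compounds**

F1 | step 3 | (R)-2-(4-allyl-2,6-dimethoxyphenoxy)-N-methoxy-N-methylpropanamide | C=CCc1cc(OC)c(O[C@H](C)C(=O)N(C)OC)c(OC)c1
F2 | step 3 | (R)-2-(4-allyl-2,6-dimethoxyphenoxy)-1-(3,4,5-trimethoxyphenyl)propan-1-one | C=CCc1cc(OC)c(O[C@H](C)C(=O)c2cc(OC)c(OC)c(OC)c2)c(OC)c1
F3 | step 1 | ethyl (S)-2-[(methylsulfonyl)oxy]propanoate | CCOC(=O)[C@H](C)OS(C)(=O)=O
F4 | step 2 | (R)-2-(4-allyl-2,6-dimethoxyphenoxy)propan-1-ol | C=CCc1cc(OC)c(O[C@H](C)CO)c(OC)c1
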